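Everything rests on the aldol relationship C14(=O)–C1–C2(O), which lies exactly where the cyclohexane (C1, C10–C14) and the ten-membered ring (C1–C10) share the quaternary carbon C1. Cutting C1–C2 opens the macrocycle and removes its most crowded centre. In the forward direction a Lewis acid lets the tetrasubstituted C14=C1 enol silane of ring A add to the tethered C2 aldehyde, so that one operation closes the ten-membered ring and sets C1 and C2. The precursor is a 1-silyloxy-2,4-dimethylcyclohexa-1,4-diene whose C10 bears the whole C9–C2 chain: C9 silyl ether, 8-hydroxy-γ-lactone, Z-C5=C6 olefin with the C16 silyl ether, and a β-silyloxy aldehyde.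

Key step: step 23

Remarks on the design (briarane numbering throughout)
* The stereodescriptors of the enol silane aldehyde and of the bicyclic hydroxy ketone map atom for atom on the target, so no structural correction is needed there.
* A 14-keto-Δ11 ring enolises at C13, which lies between C=O and C=C, not at C1. The enol silane is therefore never made by enolisation. Its position comes from a Birch reduction of an aryl silyl ether, and C20 is added later through a C11 enol triflate.
* The enol silane is a robust TIPS ether, and the aldehyde is made last, by oxidation.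
* C4 and C9 are carried as TBS ethers, which are poor leaving groups and base stable. All four acetates are installed together after ring closure.
* O2 and O14 are 1,3-syn in the target, so the ketone needs external hydride on a boron chelate, not internal hydride delivery.
* Assumption: (5R,6R)-5,6-dimethoxy-5,6-dimethyl-1,4-dioxan-2-one, 3-(tert-butyldimethylsilyloxy)propanal and 4-methoxy-2-methylphenol are taken as commercial. In step 7 the ligand antipode that gives the 4R carbinol is used.

Step 1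
Reactants: 1 but-2-yne-1,4-diol
Product: 2 4-(tert-butyldiphenylsilyloxy)but-2-yn-1-ol
Conditions: NaH (1 equiv), THF, 0 °C; TBDPSCl (excess diol)
Reagents that add atoms: tert-butyldiphenylsilyl chloride, CC(C)(C)[Si](Cl)(c1ccccc1)c1ccccc1
Why: Statistical monosilylation of the symmetrical diol through its monosodium alkoxide differentiates C16 from C7, and no stereocentre is formed.

Step 2
Reactants: 2 4-(tert-butyldiphenylsilyloxy)but-2-yn-1-ol
Product: 4 (Z)-4-(tert-butyldiphenylsilyloxy)-3-iodobut-2-en-1-ol, via cyclic vinylalanate 3 (not isolated)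
Conditions: Red-Al, THF, 0 °C; then I2, −78 °C to rt; Rochelle salt
Reagents that add atoms: iodine, II
Why: Hydroxyl-directed trans-hydroalumination of the propargylic alcohol puts aluminium on C5 in a five-membered alanate, and iodinolysis with retention leaves iodine cis and C16 trans to C7, which is the geometry of the C5=C6 olefin of the target.

Step 3
Reactants: 4 (Z)-4-(tert-butyldiphenylsilyloxy)-3-iodobut-2-en-1-ol
Product: 5 (Z)-4-(tert-butyldiphenylsilyloxy)-3-iodobut-2-enal
Conditions: MnO2, CH2Cl2, rt, used at once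
Reagents that add atoms: none
Why: Allylic oxidation with MnO2 is neutral and stops at the enal, and immediate use prevents Z/E isomerisation.

Step 4
Reactants: 5 (Z)-4-(tert-butyldiphenylsilyloxy)-3-iodobut-2-enal; 6 (5R,6R)-5,6-dimethoxy-5,6-dimethyl-1,4-dioxan-2-one
Product: 8 anti-aldol adduct (dioxanone C3 = C8, carbinol = C7), via lithium enolate 7 (not isolated)
Conditions: LiHMDS, THF, −78 °C; then 5; AcOH quench at −78 °C
Reagents that add atoms: none
Why: In this lithium enolate aldol addition of the butane-2,3-diacetal glycolate, the axial 5-methoxy group blocks one enolate face (C8), the closed transition state gives the anti-diol relationship (C7), and the hard enolate adds 1,2 to the β-iodoenal.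

Step 5
Reactants: 8 anti-aldol adduct
Product: 9 methyl (4Z)-anti-2,3-dihydroxy-5-iodo-6-(tert-butyldiphenylsilyloxy)hex-4-enoate (C9 ester, 8-OH, 7-OH)
Conditions: CSA (cat.), MeOH, rt
Reagents that add atoms: methanol, CO
Why: Acid-catalysed methanolysis removes the diacetal and gives the dihydroxy ester without touching the two stereocentres, the vinyl iodide or the TBDPS ether.

Step 6
Reactants: 9 methyl anti-dihydroxy ester
Product: 10 7,8-bis(triethylsilyl) ether of 9
Conditions: TESOTf, 2,6-lutidine, CH2Cl2, −78 to 0 °C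
Reagents that add atoms: triethylsilyl triflate, CC[Si](CC)(CC)OS(=O)(=O)C(F)(F)F
Why: Standard O-silylation gives two non-chelating and later selectively removable groups on O7 and O8.

Step 7
Reactants: 10 bis-TES vinyl iodide ester; 11 3-(tert-butyldimethylsilyloxy)propanal
Product: 12 C2–C9 ester with free (4R)-hydroxyl (C2-OTBS, C16-OTBDPS, 7,8-bis-OTES)
Conditions: CrCl2, NiCl2 (cat.), chiral oxazoline–sulfonamide ligand, THF, rt
Reagents that add atoms: none
Why: The Nozaki–Hiyama–Kishi coupling tolerates the ester and silyl ethers and keeps the olefin geometry, and the chiral chromium–sulfonamide complex selects the aldehyde face that gives the 4R carbinol.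

Step 8
Reactants: 12 C4 alcohol
Product: 13 4-O-TBS ether of 12
Conditions: TBSOTf, 2,6-lutidine, CH2Cl2, −78 °C
Reagents that add atoms: tert-butyldimethylsilyl triflate, CC(C)(C)[Si](C)(C)OS(=O)(=O)C(F)(F)F
Why: Silylation blocks the C4 hydroxyl, which is cis to C7 on the olefin and would otherwise cyclise, as a base-stable group that is a poor leaving group.

Step 9
Reactants: 13 fully protected methyl ester
Product: 14 C9 aldehyde (7,8-bis-OTES, 4-OTBS, 2-OTBS, 16-OTBDPS)
Conditions: DIBAL-H (1.1 equiv), CH2Cl2, −78 °C; Rochelle salt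
Reagents that add atoms: none
Why: Partial reduction of an α-silyloxy ester stops at the aluminium hemiacetal at −78 °C and releases the aldehyde only on work-up, so C8 is not epimerised.

Step 10
Reactants: 15 4-methoxy-2-methylphenol
Product: 16 (4-methoxy-2-methylphenoxy)triisopropylsilane
Conditions: TIPSCl, imidazole, DMF, rt
Reagents that add atoms: triisopropylsilyl chloride, CC(C)[Si](Cl)(C(C)C)C(C)C
Why: This is a standard phenol silylation, and the bulky silyl group is chosen because it becomes the enol silane and must survive until the ring closure.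

Step 11
Reactants: 16 aryl TIPS ether
Product: 17 1-(triisopropylsilyloxy)-4-methoxy-2-methylcyclohexa-1,4-diene
Conditions: Li, NH3 (l), THF, t-BuOH, −78 °C
Reagents that add atoms: none
Why: In the Birch reduction both oxygen substituents and the methyl group stay on sp2 carbons, so the single 1,4-diene has C14=C1 as the tetrasubstituted silyl enol ether and C10 and C13 as CH2, which fixes the position of the enol silane.

Step 12
Reactants: 17 bis(enol ether) diene
Product: 18 3-methyl-4-(triisopropylsilyloxy)cyclohex-3-en-1-one (C11 ketone, C10H2, C14=C1 enol silane)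
Conditions: oxalic acid (cat.), THF–H2O, 0 °C
Reagents that add atoms: water, O
Why: In this selective enol ether hydrolysis the less hindered methyl enol ether is protonated far faster than the tetrasubstituted TIPS enol ether, and the weak acid leaves the ketone unconjugated.

Step 13
Reactants: 18 ring A ketone; 14 C9 aldehyde
Product: 20 9,10-anti-8,9-anti aldol (9-OH, C11 ketone), via boron dienolate 19 (not isolated)
Conditions: c-Hex2BCl, Et3N, Et2O, 0 °C; then 14, −78 to −20 °C; pH 7 buffer–MeOH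
Reagents that add atoms: none
Why: In this boron aldol addition, enolisation takes the doubly activated C10–H, the ring-locked E-enol borinate reacts through a Zimmerman–Traxler chair (9,10-anti), and the α-silyloxy aldehyde follows its polar Felkin–Anh/Cornforth preference (8,9-anti), so C9 and C10 are set relative to C8.

Step 14
Reactants: 20 aldol
Product: 21 9-O-TBS ether of 20
Conditions: TBSOTf, 2,6-lutidine, CH2Cl2, −78 °C
Reagents that add atoms: tert-butyldimethylsilyl triflate, CC(C)(C)[Si](C)(C)OS(=O)(=O)C(F)(F)F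
Why: Silylation under weakly basic conditions protects the β-hydroxy ketone against retro-aldol cleavage before the strong-base step.

Step 15
Reactants: 21 β-silyloxy ketone
Product: 23 C11 enol triflate (C11=C12), via potassium enolate 22 (not isolated)
Conditions: KHMDS (1.1 equiv), THF, −78 °C; Comins' reagent
Reagents that add atoms: N-(5-chloro-2-pyridyl)bis(trifluoromethanesulfonimide), O=S(=O)(N(c1ccc(Cl)cn1)S(=O)(=O)C(F)(F)F)C(F)(F)F
Why: Kinetic deprotonation removes a proton from the unhindered C12 methylene and not the tertiary C10–H, and O-triflation fixes the double bond at C11=C12.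

Step 16
Reactants: 23 enol triflate
Product: 24 complete ring A: 1-TIPSO-2,4-dimethylcyclohexa-1,4-diene with the protected chain on C10
Conditions: MeMgBr, Fe(acac)3 (5 mol %), THF–NMP, −30 °C
Reagents that add atoms: methylmagnesium bromide, C[Mg]Br
Why: Iron-catalysed Kumada-type coupling of the alkenyl triflate installs C20 without moving the double bond, and the substrate carries no carbonyl group at this stage.

Step 17
Reactants: 24 fully silylated diene
Product: 25 7,8-diol
Conditions: PPTS (cat.), MeOH–CH2Cl2, 0 °C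
Reagents that add atoms: none
Why: Acid-catalysed methanolysis discriminates by silyl size, so the two TES ethers are cleaved while the TBS and TBDPS ethers and the hindered tetrasubstituted TIPS enol ether are retained.

Step 18
Reactants: 25 7,8-diol; 26 acryloyl chloride
Product: 27 7-O-acrylate with free 8-OH
Conditions: i-Pr2NEt, CH2Cl2, −78 °C
Reagents that add atoms: none
Why: Selective O-acylation takes the allylic C7 hydroxyl, because the C8 hydroxyl is buried between two branched carbons.

Step 19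
Reactants: 27 hydroxy acrylate
Product: 28 C8 ketone (7-acryloyloxy ketone)
Conditions: Dess–Martin periodinane, pyridine, CH2Cl2, 0 °C
Reagents that add atoms: none
Why: The buffered Dess–Martin oxidation is neutral enough for the enol silane and for the configurationally sensitive C7, and it removes the auxiliary C8 stereocentre after it has done its work.

Step 20
Reactants: 28 acryloyloxy ketone
Product: 29 8-hydroxy-17-methyl-γ-lactone (C2-OTBS)
Conditions: Cu(OAc)2·H2O (5 mol %), dppf, (Me2HSi)2O, THF, rt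
Reagents that add atoms: none
Why: In this copper hydride-catalysed reductive aldol cyclisation, conjugate reduction of the acrylate gives a copper enolate that adds to the adjacent C8 ketone, the compact cyclic transition state places 8-OH and the C17 methyl cis, and the bulky C9 residue ends up trans to C6 on the new five-membered ring (C8).

Step 21
Reactants: 29 lactone, C2-OTBS
Product: 30 C2 primary alcohol
Conditions: HF·pyridine, excess pyridine, THF, 0 °C
Reagents that add atoms: none
Why: Buffered fluoride removes the unhindered primary TBS ether much faster than the secondary TBS ethers, the TBDPS ether or the shielded TIPS enol ether.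

Step 22
Reactants: 30 primary alcohol
Product: 31 ring A enol silane with C2 aldehyde chain (key-step precursor)
Conditions: Dess–Martin periodinane, pyridine, CH2Cl2, 0 °C
Reagents that add atoms: none
Why: The buffered Dess–Martin oxidation forms the β-silyloxy aldehyde without base-induced elimination and without attacking the enol silane.

Step 23
Reactants: 31 enol silane aldehyde
Product: 32 bicyclic 2-hydroxy-14-ketone (4,9-bis-OTBS, 16-OTBDPS, 8-OH)
Conditions: BF3·OEt2 (3 equiv), 2,6-di-tert-butyl-4-methylpyridine, CH2Cl2 (1 mM, slow addition of 31), −78 °C; aq. NaHCO3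
Reagents that add atoms: none
Why: Proposed new method: BF3 binds the C2 aldehyde, the C14=C1 enol silane attacks it through C1 in an open antiperiplanar transition state and the silyl group leaves as the fluorosilane, giving the boron aldolate of the β-hydroxy ketone; the closest known reaction type is the Lewis acid-mediated intramolecular Mukaiyama aldol closure of eight-membered carbocycles at fully substituted enol silane carbons, which has not been extended to a ten-membered ring closed at a quaternary carbon. The ring forms by a 10-(enolexo)-exo-trig closure, helped by high dilution and by the Z-olefin, the lactone and ring A, which take rotors out of the tether. C1 is controlled by C10: both of its ring neighbours (C1 and C11) are trigonal and methyl-substituted, so A-strain leaves the C9 branch only the pseudo-axial position, where it screens the β-face of C14=C1, and bond formation on the α-face gives the trans ring fusion. C2 is controlled by the open transition state together with the polar 1,3-anti induction of the C4 silyl ether under a monodentate Lewis acid, and the target has exactly this 2,4-anti relationship. The step needs reaction at C1 only and no enolisation or β-elimination of the aldehyde; this is secured because the enol silane position is fixed by its origin, no other π-nucleophile of similar strength is present, the hindered pyridine scavenges acid, and O4 is a poor leaving group as its silyl ether.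

Step 24
Reactants: 32 2-hydroxy-14-ketone
Product: 34 2,14-syn-diol (14α-OH), via diethylboron chelate 33 (not isolated)
Conditions: Et2BOMe, THF–MeOH (4:1), −78 °C; NaBH4; AcOH, then MeOH azeotrope
Reagents that add atoms: none
Why: In the Narasaka–Prasad reduction the boron chelate between O2 and O14 is attacked by external hydride in the sense that leads to the chair boronate, which should give the 1,3-syn diol and thus the 14α (axial) alcohol.

Step 25
Reactants: 34 diol, 4,9-bis-OTBS
Product: 35 2,4,8,9,14-pentaol, 16-OTBDPS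
Conditions: 48% aq. HF, MeCN, 0 °C
Reagents that add atoms: none
Why: Acidic fluoride cleaves the two secondary TBS ethers, while the far more acid-stable primary TBDPS ether stays on O16.

Step 26
Reactants: 35 pentaol
Product: 36 2,4,9,14-tetraacetate (Δ11, 8-OH free, 16-OTBDPS)
Conditions: Ac2O, pyridine, DMAP (cat.), CH2Cl2, rt
Reagents that add atoms: acetic anhydride, CC(=O)OC(C)=O
Why: Acylation takes all four secondary hydroxyls in one operation, and the hindered tertiary C8 hydroxyl does not react under these conditions.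

Step 27
Reactants: 36 tetraacetate alkene
Product: 37 11β-hydroxy-12α-bromide
Conditions: NBS, acetone–H2O (4:1), 0 °C, dark
Reagents that add atoms: N-bromosuccinimide, O=C1CCC(=O)N1Br; water, O
Why: In this bromohydrin formation the electron-rich C11=C12 reacts in preference to C5=C6, which is deactivated by three allylic oxygens, and only the α-bromonium ion can open in both the Markovnikov and the trans-diaxial (Fürst–Plattner) sense, by attack of water on C11 from the β-face.

Step 28
Reactants: 37 bromohydrin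
Product: 38 11β,12β-epoxide, 16-OTBDPS
Conditions: DBU, CH2Cl2, 0 °C to rt
Reagents that add atoms: none
Why: Intramolecular SN2 displacement of the antiperiplanar 12α-bromide by O11, with inversion at C12, gives the β-epoxide on the same face as C15, which direct peracid attack on the more open α-face would not give.

Step 29
Reactants: 38 silyl-protected epoxide
Product: 39 CNP0104124.1 (target)
Conditions: TBAF, AcOH (1:1), THF, 0 °C to rt
Reagents that add atoms: none
Why: Acetic acid-buffered fluoride desilylation frees the C16 alcohol without opening the epoxide and suppresses acetate migration.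

Compound list
1 | but-2-yne-1,4-diol | OCC#CCO | starting material
2 | 4-(tert-butyldiphenylsilyloxy)but-2-yn-1-ol | OCC#CCO[Si](c1ccccc1)(c1ccccc1)C(C)(C)C | intermediate
3 | cyclic vinylalanate (Al on C5 and O7), sodium salt | [Na+].COCCO[Al-]1(OCCOC)OCC=C1CO[Si](c2ccccc2)(c2ccccc2)C(C)(C)C | intermediate
4 | (Z)-4-(tert-butyldiphenylsilyloxy)-3-iodobut-2-en-1-ol | OC/C=C(/CO[Si](c1ccccc1)(c1ccccc1)C(C)(C)C)I | intermediate
5 | (Z)-4-(tert-butyldiphenylsilyloxy)-3-iodobut-2-enal | O=C/C=C(/CO[Si](c1ccccc1)(c1ccccc1)C(C)(C)C)I | intermediate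
6 | (5R,6R)-5,6-dimethoxy-5,6-dimethyl-1,4-dioxan-2-one | O=C1CO[C@](OC)(C)[C@@](OC)(C)O1 | starting material
7 | lithium enolate of 6 | [Li+].[O-]C1=CO[C@](OC)(C)[C@@](OC)(C)O1 | intermediate
8 | anti-aldol adduct of 6 and 5 | O=C1[C@H]([C@@H](O)/C=C(/CO[Si](c2ccccc2)(c2ccccc2)C(C)(C)C)I)O[C@](OC)(C)[C@@](OC)(C)O1 | intermediate
9 | methyl anti-7,8-dihydroxy ester (C9 ester, C5 iodide) | COC(=O)[C@@H](O)[C@H](/C=C(/CO[Si](c1ccccc1)(c1ccccc1)C(C)(C)C)I)O | intermediate
10 | 7,8-bis-TES ether of 9 | COC(=O)[C@@H](O[Si](CC)(CC)CC)[C@H](/C=C(/CO[Si](c1ccccc1)(c1ccccc1)C(C)(C)C)I)O[Si](CC)(CC)CC | intermediate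
11 | 3-(tert-butyldimethylsilyloxy)propanal | O=CCCO[Si](C)(C)C(C)(C)C | starting material
12 | C2–C9 ester, free (4R)-OH | COC(=O)[C@@H](O[Si](CC)(CC)CC)[C@H](/C=C(/CO[Si](c1ccccc1)(c1ccccc1)C(C)(C)C)[C@H](O)CCO[Si](C)(C)C(C)(C)C)O[Si](CC)(CC)CC | intermediate
13 | C2–C9 ester, 4-OTBS | COC(=O)[C@@H](O[Si](CC)(CC)CC)[C@H](/C=C(/CO[Si](c1ccccc1)(c1ccccc1)C(C)(C)C)[C@H](O[Si](C)(C)C(C)(C)C)CCO[Si](C)(C)C(C)(C)C)O[Si](CC)(CC)CC | intermediate
14 | C9 aldehyde | O=C[C@@H](O[Si](CC)(CC)CC)[C@H](/C=C(/CO[Si](c1ccccc1)(c1ccccc1)C(C)(C)C)[C@H](O[Si](C)(C)C(C)(C)C)CCO[Si](C)(C)C(C)(C)C)O[Si](CC)(CC)CC | intermediate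
15 | 4-methoxy-2-methylphenol | COc1ccc(O)c(C)c1 | starting material
16 | (4-methoxy-2-methylphenoxy)triisopropylsilane | COc1ccc(O[Si](C(C)C)(C(C)C)C(C)C)c(C)c1 | intermediate
17 | 1-(triisopropylsilyloxy)-4-methoxy-2-methylcyclohexa-1,4-diene | COC1=CCC(O[Si](C(C)C)(C(C)C)C(C)C)=C(C)C1 | intermediate
18 | 3-methyl-4-(triisopropylsilyloxy)cyclohex-3-en-1-one | O=C1CCC(O[Si](C(C)C)(C(C)C)C(C)C)=C(C)C1 | intermediate
19 | dicyclohexylboron dienolate of 18 | CC1=C(O[Si](C(C)C)(C(C)C)C(C)C)CCC(OB(C2CCCCC2)C2CCCCC2)=C1 | intermediate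
20 | aldol: 9-OH, C11 ketone | CC(C)[Si](C(C)C)(C(C)C)OC1=C(C)[C@@H]([C@@H](O)[C@@H](O[Si](CC)(CC)CC)[C@H](/C=C(/CO[Si](c2ccccc2)(c2ccccc2)C(C)(C)C)[C@H](O[Si](C)(C)C(C)(C)C)CCO[Si](C)(C)C(C)(C)C)O[Si](CC)(CC)CC)C(=O)CC1 | intermediate
21 | 9-OTBS ketone | CC(C)[Si](C(C)C)(C(C)C)OC1=C(C)[C@@H]([C@@H](O[Si](C)(C)C(C)(C)C)[C@@H](O[Si](CC)(CC)CC)[C@H](/C=C(/CO[Si](c2ccccc2)(c2ccccc2)C(C)(C)C)[C@H](O[Si](C)(C)C(C)(C)C)CCO[Si](C)(C)C(C)(C)C)O[Si](CC)(CC)CC)C(=O)CC1 | intermediate
22 | potassium C11=C12 enolate of 21 | CC(C)[Si](C(C)C)(C(C)C)OC1=C(C)[C@@H]([C@@H](O[Si](C)(C)C(C)(C)C)[C@@H](O[Si](CC)(CC)CC)[C@H](/C=C(/CO[Si](c2ccccc2)(c2ccccc2)C(C)(C)C)[C@H](O[Si](C)(C)C(C)(C)C)CCO[Si](C)(C)C(C)(C)C)O[Si](CC)(CC)CC)C([O-])=CC1.[K+] | intermediate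
23 | C11 enol triflate | CC(C)[Si](C(C)C)(C(C)C)OC1=C(C)[C@@H]([C@@H](O[Si](C)(C)C(C)(C)C)[C@@H](O[Si](CC)(CC)CC)[C@H](/C=C(/CO[Si](c2ccccc2)(c2ccccc2)C(C)(C)C)[C@H](O[Si](C)(C)C(C)(C)C)CCO[Si](C)(C)C(C)(C)C)O[Si](CC)(CC)CC)C(OS(=O)(=O)C(F)(F)F)=CC1 | intermediate
24 | ring A diene, chain fully silylated | CC(C)[Si](C(C)C)(C(C)C)OC1=C(C)[C@@H]([C@@H](O[Si](C)(C)C(C)(C)C)[C@@H](O[Si](CC)(CC)CC)[C@H](/C=C(/CO[Si](c2ccccc2)(c2ccccc2)C(C)(C)C)[C@H](O[Si](C)(C)C(C)(C)C)CCO[Si](C)(C)C(C)(C)C)O[Si](CC)(CC)CC)C(C)=CC1 | intermediate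
25 | 7,8-diol | CC(C)[Si](C(C)C)(C(C)C)OC1=C(C)[C@@H]([C@@H](O[Si](C)(C)C(C)(C)C)[C@@H](O)[C@H](/C=C(/CO[Si](c2ccccc2)(c2ccccc2)C(C)(C)C)[C@H](O[Si](C)(C)C(C)(C)C)CCO[Si](C)(C)C(C)(C)C)O)C(C)=CC1 | intermediate
26 | acryloyl chloride | C=CC(=O)Cl | starting material
27 | 7-O-acrylate, 8-OH | CC(C)[Si](C(C)C)(C(C)C)OC1=C(C)[C@@H]([C@@H](O[Si](C)(C)C(C)(C)C)[C@@H](O)[C@H](/C=C(/CO[Si](c2ccccc2)(c2ccccc2)C(C)(C)C)[C@H](O[Si](C)(C)C(C)(C)C)CCO[Si](C)(C)C(C)(C)C)OC(=O)C=C)C(C)=CC1 | intermediate
28 | C8 ketone, 7-O-acrylate | CC(C)[Si](C(C)C)(C(C)C)OC1=C(C)[C@@H]([C@@H](O[Si](C)(C)C(C)(C)C)C(=O)[C@H](/C=C(/CO[Si](c2ccccc2)(c2ccccc2)C(C)(C)C)[C@H](O[Si](C)(C)C(C)(C)C)CCO[Si](C)(C)C(C)(C)C)OC(=O)C=C)C(C)=CC1 | intermediate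
29 | hydroxy lactone, C2-OTBS | CC(C)[Si](C(C)C)(C(C)C)OC1=C(C)[C@@H]([C@@H](O[Si](C)(C)C(C)(C)C)[C@@]2(O)[C@H](/C=C(/CO[Si](c3ccccc3)(c3ccccc3)C(C)(C)C)[C@H](O[Si](C)(C)C(C)(C)C)CCO[Si](C)(C)C(C)(C)C)OC(=O)[C@@H]2C)C(C)=CC1 | intermediate
30 | hydroxy lactone, C2-OH | CC(C)[Si](C(C)C)(C(C)C)OC1=C(C)[C@@H]([C@@H](O[Si](C)(C)C(C)(C)C)[C@@]2(O)[C@H](/C=C(/CO[Si](c3ccccc3)(c3ccccc3)C(C)(C)C)[C@H](O[Si](C)(C)C(C)(C)C)CCO)OC(=O)[C@@H]2C)C(C)=CC1 | intermediate
31 | ring A enol silane with C2 aldehyde chain | CC(C)[Si](C(C)C)(C(C)C)OC1=C(C)[C@@H]([C@@H](O[Si](C)(C)C(C)(C)C)[C@@]2(O)[C@H](/C=C(/CO[Si](c3ccccc3)(c3ccccc3)C(C)(C)C)[C@H](O[Si](C)(C)C(C)(C)C)CC=O)OC(=O)[C@@H]2C)C(C)=CC1 | intermediate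
32 | bicyclic 2-hydroxy-14-ketone | O=C1CC=C(C)[C@@H]2[C@@H](O[Si](C)(C)C(C)(C)C)[C@@]3(O)[C@H](/C=C(/CO[Si](c4ccccc4)(c4ccccc4)C(C)(C)C)[C@H](O[Si](C)(C)C(C)(C)C)C[C@@H](O)[C@@]12C)OC(=O)[C@@H]3C | intermediate
33 | 2-O-diethylboron chelate of 32 | O=C1CC=C(C)[C@@H]2[C@@H](O[Si](C)(C)C(C)(C)C)[C@@]3(O)[C@H](/C=C(/CO[Si](c4ccccc4)(c4ccccc4)C(C)(C)C)[C@H](O[Si](C)(C)C(C)(C)C)C[C@@H](OB(CC)CC)[C@@]12C)OC(=O)[C@@H]3C | intermediate
34 | 2,14-syn-diol | O[C@H]1CC=C(C)[C@@H]2[C@@H](O[Si](C)(C)C(C)(C)C)[C@@]3(O)[C@H](/C=C(/CO[Si](c4ccccc4)(c4ccccc4)C(C)(C)C)[C@H](O[Si](C)(C)C(C)(C)C)C[C@@H](O)[C@@]12C)OC(=O)[C@@H]3C | intermediate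
35 | 2,4,8,9,14-pentaol, 16-OTBDPS | O[C@H]1CC=C(C)[C@@H]2[C@@H](O)[C@@]3(O)[C@H](/C=C(/CO[Si](c4ccccc4)(c4ccccc4)C(C)(C)C)[C@H](O)C[C@@H](O)[C@@]12C)OC(=O)[C@@H]3C | intermediate
36 | 2,4,9,14-tetraacetate, Δ11 | CC(=O)O[C@H]1CC=C(C)[C@@H]2[C@@H](OC(C)=O)[C@@]3(O)[C@H](/C=C(/CO[Si](c4ccccc4)(c4ccccc4)C(C)(C)C)[C@H](OC(C)=O)C[C@@H](OC(C)=O)[C@@]12C)OC(=O)[C@@H]3C | intermediate
37 | 11β-hydroxy-12α-bromide | CC(=O)O[C@H]1C[C@@H](Br)[C@@](O)(C)[C@@H]2[C@@H](OC(C)=O)[C@@]3(O)[C@H](/C=C(/CO[Si](c4ccccc4)(c4ccccc4)C(C)(C)C)[C@H](OC(C)=O)C[C@@H](OC(C)=O)[C@@]12C)OC(=O)[C@@H]3C | intermediate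
38 | 11β,12β-epoxide, 16-OTBDPS | CC(=O)O[C@H]1C[C@@H]2O[C@]2(C)[C@@H]2[C@@H](OC(C)=O)[C@@]3(O)[C@H](/C=C(/CO[Si](c4ccccc4)(c4ccccc4)C(C)(C)C)[C@H](OC(C)=O)C[C@@H](OC(C)=O)[C@@]12C)OC(=O)[C@@H]3C | intermediate
39 | CNP0104124.1 | CC(=O)O[C@H]1C[C@@H]2O[C@]2(C)[C@@H]2[C@@H](OC(C)=O)[C@@]3(O)[C@H](/C=C(/CO)[C@H](OC(C)=O)C[C@@H](OC(C)=O)[C@@]12C)OC(=O)[C@@H]3C | target

Total step count: 29. Longest linear sequence: 26 (steps 1–9, then 13–29). Steps 10–12 form the parallel ring A branch.

Steps most likely to fail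

1. Step 23 (ring closure). Possible failures are oligomerisation instead of cyclisation, protodesilylation of the enol silane before C–C bond formation, or attack on the face of C1 that gives the cis fusion. The fallback makes the same bond by a samarium Reformatsky-type aldol, a known way to close medium rings. It sets out from 31. NBS in THF at −78 °C converts the enol silane regiospecifically into the 1-bromo-14-keto aldehyde F1, and either C1 epimer serves. Slow addition of F1 to SmI2 in THF at −78 °C generates the samarium(III) enolate, which chelates the aldehyde and cyclises, and the route is rejoined at 32.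

2. Step 24 (C14 reduction). The risk is poor facial selectivity. The α-face of the ketone is the more open one, so hydride may enter there in spite of the chelate and give the 14β-alcohol. The fallback accepts this attack and then inverts C14.
   * It sets out from 32, which is acetylated (Ac2O, pyridine, DMAP) to the 2-O-acetyl ketone F2.
   * NaBH4 in MeOH gives the 14β-alcohol F3.
   * Tf2O and pyridine give the 14β-triflate F4.
   * CsOAc with 18-crown-6 in toluene displaces the triflate with inversion to the 2,14α-diacetate F5.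
   * Aqueous HF in MeCN gives the 4,9-diol F6, and acetylation of F6 rejoins the route at 36.

3. Step 13 (fragment union). Possible failures are competing enolisation at C12, isomerisation of the β,γ-enone, or an insufficient preference for one aldehyde face in the closed transition state. The fallback fixes the nucleophile beforehand and uses an open transition state. It sets out from 18, which with TMSOTf and Et3N gives the 1-trimethylsilyloxy-4-triisopropylsilyloxy diene F7. A BF3·OEt2-mediated Mukaiyama aldol addition of F7 to 14 at −78 °C should then react at C10, the less hindered TMS enol ether terminus, under Felkin control. The route is rejoined at 20.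

Further compounds
F1 | step 23 | 1-bromo-14-keto aldehyde (C1 epimers) | O=C1C(C)(Br)[C@@H]([C@@H](O[Si](C)(C)C(C)(C)C)[C@@]2(O)[C@H](/C=C(/CO[Si](c3ccccc3)(c3ccccc3)C(C)(C)C)[C@H](O[Si](C)(C)C(C)(C)C)CC=O)OC(=O)[C@@H]2C)C(C)=CC1
F2 | step 24 | 2-O-acetyl-14-ketone | O=C1CC=C(C)[C@@H]2[C@@H](O[Si](C)(C)C(C)(C)C)[C@@]3(O)[C@H](/C=C(/CO[Si](c4ccccc4)(c4ccccc4)C(C)(C)C)[C@H](O[Si](C)(C)C(C)(C)C)C[C@@H](OC(C)=O)[C@@]12C)OC(=O)[C@@H]3C
F3 | step 24 | 2-O-acetyl-14β-alcohol | O[C@@H]1CC=C(C)[C@@H]2[C@@H](O[Si](C)(C)C(C)(C)C)[C@@]3(O)[C@H](/C=C(/CO[Si](c4ccccc4)(c4ccccc4)C(C)(C)C)[C@H](O[Si](C)(C)C(C)(C)C)C[C@@H](OC(C)=O)[C@@]12C)OC(=O)[C@@H]3C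
F4 | step 24 | 14β-triflate | O=S(=O)(O[C@@H]1CC=C(C)[C@@H]2[C@@H](O[Si](C)(C)C(C)(C)C)[C@@]3(O)[C@H](/C=C(/CO[Si](c4ccccc4)(c4ccccc4)C(C)(C)C)[C@H](O[Si](C)(C)C(C)(C)C)C[C@@H](OC(C)=O)[C@@]12C)OC(=O)[C@@H]3C)C(F)(F)F
F5 | step 24 | 2,14α-diacetate, 4,9-bis-OTBS | CC(=O)O[C@H]1CC=C(C)[C@@H]2[C@@H](O[Si](C)(C)C(C)(C)C)[C@@]3(O)[C@H](/C=C(/CO[Si](c4ccccc4)(c4ccccc4)C(C)(C)C)[C@H](O[Si](C)(C)C(C)(C)C)C[C@@H](OC(C)=O)[C@@]12C)OC(=O)[C@@H]3C
F6 | step 24 | 2,14α-diacetate, 4,9-diol | CC(=O)O[C@H]1CC=C(C)[C@@H]2[C@@H](O)[C@@]3(O)[C@H](/C=C(/CO[Si](c4ccccc4)(c4ccccc4)C(C)(C)C)[C@H](O)C[C@@H](OC(C)=O)[C@@]12C)OC(=O)[C@@H]3C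
F7 | step 13 | 1-trimethylsilyloxy-4-triisopropylsilyloxy-3-methylcyclohexa-1,3-diene | CC1=C(O[Si](C(C)C)(C(C)C)C(C)C)CCC(O[Si](C)(C)C)=C1
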